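**Numbering used throughout.** 1 methyl sinapate; 2 bromoacetaldehyde diethyl acetal; 3 acetal ether; 4 aryloxyacetaldehyde; 5 isopropenylmagnesium bromide; 6 hydroxy ester; 7 diol; 8 tert-butyldimethylsilyl chloride; 9 silylated isopropenyl carbinol; 10 triethyl orthoacetate; 11 mixed orthoester; 12 ketene acetal; 13 ethyl ester; 14 N,O-dimethylhydroxylamine hydrochloride; 15 N-methoxy-N-methylamide; 16 enone; 17 (R)-alcohol silyl ether; 18 target. Side-chain locants: C1 is the OCH2 carbon, C2=C3 the trisubstituted alkene (methyl on C3), C4 and C5 the methylenes, C6 the carbinol carbon, C7=C8 the isopropenyl alkene.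

## Analysis of the target

The target 18 is acyclic apart from one benzene ring: a sinapyl alcohol unit (3,5-dimethoxy, with an (E)-3-hydroxyprop-1-enyl chain para to the phenolic oxygen) whose phenolic oxygen is bound to C1 of a (2E,6R)-6-hydroxy-3,7-dimethylocta-2,7-dienyl chain. There is a single stereocentre, C6, and the SMILES reads as R (O > C7 > C5 > H). It is separated from every other stereochemical element by two methylene groups, so nothing in the molecule can relay selectivity to it and it has to be set by a reagent. Two alkenes have defined geometry: the cinnamyl alkene (E), which is bought, and the trisubstituted C2=C3 alkene (E), which is not. The sensitive groups are the electron-rich cinnamyl alcohol, the allyl aryl ether at C1 and the secondary allylic alcohol at C6; all three ionise or transpose under acid, and the two allylic hydroxyls must be told apart. The difficulty is therefore selectivity, not complexity: E geometry at C2=C3, one unbiased carbinol centre, and a phenolic oxygen flanked by two methoxy groups. The strategy rests on the fact that C2=C3 with its C3 methyl lies γ,δ to C6. With C6 at the carboxyl oxidation level the chain is a 4-methylhex-4-enoate, the product of a Claisen rearrangement of an isopropenyl carbinol whose carbinol carbon becomes C2 and already carries C1 with the aryl ether oxygen.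

## Retrosynthetic reasoning

The cinnamyl hydroxyl of 18 is masked as the silyl ether in 17. It must be distinguished from the C6 hydroxyl, and it must be blocked during the rearrangement, where a free primary allylic alcohol would undergo its own orthoester exchange. The last step is a desilylation.

The C6–H bond of 17 is cut to give the enone 16. The stereocentre is placed last among the skeletal operations, so every earlier intermediate can be racemic or achiral. The forward step is a Corey–Bakshi–Shibata reduction in which the isopropenyl group is the large substituent and the unbranched chain the small one.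

The C6–C7 bond of 16 is cut to the N-methoxy-N-methylamide 15 and the Grignard reagent 5. An amide of this type stops at the ketone, so C6 arrives at the right oxidation level in one step.

The amide 15 is traced to the ethyl ester 13 and the amine salt 14. Going through the amide avoids a partial reduction of the ester to an aldehyde, which is hard to stop cleanly.

The C4–C5 bond of 13 is cut, with transposition of the alkene, to the isopropenyl carbinol 9 and the orthoester 10, by way of the ketene acetal 12. This is the one disconnection that builds the chain, and it is made here because the forward rearrangement creates exactly the C2=C3 alkene with its C3 methyl. The forward reaction has to deliver E geometry and must leave the silyl ether and the aryl ether alone. The carbinol centre of 9 is destroyed, so 9 is needed only as the racemate.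

The silyl ether 9 is traced to the diol 7 and the silyl chloride 8, and 7 to the hydroxy ester 6 by reduction of the cinnamate. The ester is kept until this point because an electron-poor enoate survives the aqueous acid needed two steps earlier, which a cinnamyl alcohol or its silyl ether would not.

The bond between the carbinol carbon and the isopropenyl group of 6 is cut to the aldehyde 4 and a second portion of 5. The forward addition has to take the aldehyde and leave the conjugated methyl ester.

The aldehyde 4 comes from the acetal 3, and the O–CH2 bond of 3 is cut to the phenol 1 and the bromide 2. The phenolic oxygen is alkylated first, while the molecule is at its most robust.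

## Alternatives that were turned down

Alternative 1: Here the C6 hydroxyl and the C7=C8 alkene are traced to a 6,7-epoxide with a hydroxyl on C8, so that the precursor is the 8-hydroxygeranyl ether A1 of 1. Forward, the C8 allylic alcohol of A1 would be epoxidised with t-BuOOH, Ti(OiPr)4 and D-(−)-diisopropyl tartrate (Sharpless asymmetric epoxidation) to the (6R,7R)-epoxy alcohol A2. The C8 hydroxyl would then be converted to an iodide and reduced with zinc, which opens the oxirane and leaves the C6–O bond and its configuration untouched; reduction of the cinnamate would finish. In its favour, (E)-2-methylalk-2-en-1-ols are among the best substrates for this epoxidation, the facial selectivity follows a firm mnemonic, and the E C2=C3 alkene comes ready-made in the geranyl skeleton. Against it, A1 requires oxidation of a geranyl unit at C8 in the presence of two other allylic sites (SeO2 chemistry, prone to over-oxidation) or a pre-oxidised, protected C10 halide made in several steps. The epoxy iodide reduction must be run on a molecule with an ionisable allyl aryl ether, and three operations follow the key step. On the enantioselective step itself this alternative is stronger than the chosen route, whose reduction must tell an isopropenyl group from an unbranched chain. In exchange the chosen route needs no regioselective C–H oxidation, builds the chain from cheap two- and three-carbon reagents, and sets the stereocentre on the ketone 16, where the step can be repeated. The step counts are about equal.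

Alternative 2: The C2=C3 alkene is assembled by carbometalation: the C3–CH3 and C1–C2 bonds are cut, leading to the silylated (R)-enynol A3 and formaldehyde A4. Forward, Cp2ZrCl2-catalysed syn addition of AlMe3 across the terminal alkyne of A3 places methyl on C3 and aluminium on C2; conversion to the alanate and trapping with A4 gives the (2E,6R)-dienol A5. A5 would be joined to 1 by a Mitsunobu etherification, then reduced and desilylated. In its favour, syn-carboalumination gives the E alkene with isomeric purity at least equal to that of the Claisen rearrangement. The plan is also convergent, since the C10 unit is complete and enantioenriched before it meets the arene; on convergence it is the stronger plan. Against it, the key step does not address the stereocentre: A3 still has to be made enantioselectively, on a small, volatile compound without a chromophore, so the hard part is moved and not removed. AlMe3 is pyrophoric and used in excess, the allylic silyl ether sits next to a strong Lewis acid, and the Mitsunobu coupling of a primary allylic alcohol with a hindered phenol can divert into SN2′ substitution. The chosen strategy gives the same alkene geometry from 10 and a trace of weak acid, carries a non-volatile, UV-active arene from the first step, and has a comparable step count.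

Alternative 3: The C6–C7 bond is cut, giving the C6 aldehyde A7 and 2-bromopropene A8; A7 would come from O-geranylation of 1 to the geranyl ether A6 and oxidative cleavage of its distal alkene through the terminal epoxide. Forward, A7 and A8 would be coupled by divalent chromium (CrCl2) with catalytic NiCl2 and a chiral oxazoline–sulfonamide ligand (asymmetric Nozaki–Hiyama–Kishi reaction), forming C6–C7 and the (R)-carbinol of A9 in one step; reduction of the ester would give the target. In its favour, this is the shortest plan, roughly six steps against ten. The organochromium reagent ignores the cinnamate, so no protecting group is needed, and the E alkene is bought. On step and protecting-group economy it is clearly stronger than the chosen route. Against it, everything depends on the enantioselectivity of one step with an unbranched, flexible aliphatic aldehyde and the smallest alkenyl halide, a pairing for which the ligand has to be tuned. The ligand is not a stock item and is needed in amounts close to that of the chromium salt, CrCl2 is toxic and air-sensitive, and cleaving one of two trisubstituted alkenes in A6 needs care. The chosen route is longer, but each step uses catalogue reagents with a well-understood selectivity model. It also separates bond construction (steps 6 and 8) from stereocontrol (step 9), so a shortfall in enantioselectivity can be corrected without rebuilding the skeleton.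

Key step: step 6

Remark: compounds 6, 7, 9, 11 and 12 are racemic by design, because their only stereocentre becomes the sp2 carbon C2 in step 6.

## Route

Step 1
Reactants: 1 methyl sinapate; 2 bromoacetaldehyde diethyl acetal
Product: 3 methyl (E)-3-[4-(2,2-diethoxyethoxy)-3,5-dimethoxyphenyl]prop-2-enoate
Conditions: K2CO3, KI (cat.), DMF, 110 °C
Reagents that add atoms: bromoacetaldehyde diethyl acetal (2), CCOC(CBr)OCC
Why: Williamson etherification: the phenoxide of 1 displaces bromide from 2 by SN2, iodide exchange speeds the sluggish β,β-dialkoxyethyl electrophile, and the methyl ester is inert to anhydrous K2CO3.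

Step 2
Reactants: 3 methyl (E)-3-[4-(2,2-diethoxyethoxy)-3,5-dimethoxyphenyl]prop-2-enoate
Product: 4 methyl (E)-3-[3,5-dimethoxy-4-(2-oxoethoxy)phenyl]prop-2-enoate
Conditions: CF3CO2H–H2O (1:1), CHCl3, 0 °C to rt; crude product dried azeotropically (toluene) and used at once
Reagents that add atoms: water, O
Why: Acid-catalysed acetal hydrolysis; the electron-poor enoate tolerates aqueous acid, and because both ortho positions carry methoxy groups the aldehyde cannot cyclise onto the ring to a benzofuran.

Step 3
Reactants: 4 methyl (E)-3-[3,5-dimethoxy-4-(2-oxoethoxy)phenyl]prop-2-enoate; 5 isopropenylmagnesium bromide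
Product: 6 methyl (E)-3-[4-(2-hydroxy-3-methylbut-3-enyloxy)-3,5-dimethoxyphenyl]prop-2-enoate (racemic)
Conditions: CH2=C(CH3)MgBr (1.1 equiv), THF, −78 °C; then aq. NH4Cl
Reagents that add atoms: isopropenylmagnesium bromide (5), C=C(C)[Mg]Br
Why: Grignard 1,2-addition; at −78 °C with a small excess of 5 the α-aryloxy aldehyde should react far faster than the conjugated methyl ester, and the new carbinol centre is left racemic because step 6 destroys it.

Step 4
Reactants: 6 methyl (E)-3-[4-(2-hydroxy-3-methylbut-3-enyloxy)-3,5-dimethoxyphenyl]prop-2-enoate (racemic)
Product: 7 rac-1-{4-[(E)-3-hydroxyprop-1-enyl]-2,6-dimethoxyphenoxy}-3-methylbut-3-en-2-ol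
Conditions: i-Bu2AlH (3.5 equiv), CH2Cl2, −78 to −20 °C; aq. potassium sodium tartrate
Reagents that add atoms: none
Why: Aluminium hydride 1,2-reduction of the cinnamate to the allylic alcohol; one equivalent of hydride is consumed by the free hydroxyl, and at low temperature the alkenes and the aryl ether are untouched.

Step 5
Reactants: 7 rac-1-{4-[(E)-3-hydroxyprop-1-enyl]-2,6-dimethoxyphenoxy}-3-methylbut-3-en-2-ol; 8 tert-butyldimethylsilyl chloride
Product: 9 rac-1-{4-[(E)-3-(tert-butyldimethylsilyloxy)prop-1-enyl]-2,6-dimethoxyphenoxy}-3-methylbut-3-en-2-ol
Conditions: t-BuMe2SiCl (1.05 equiv), imidazole, CH2Cl2, −20 to 0 °C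
Reagents that add atoms: tert-butyldimethylsilyl chloride (8), CC(C)(C)[Si](C)(C)Cl
Why: Selective silylation of the unhindered primary allylic hydroxyl over the secondary hydroxyl flanked by the isopropenyl and aryloxymethyl groups; this blocks the only other alcohol that could exchange with the orthoester in step 6.

Step 6
Reactants: 9 rac-1-{4-[(E)-3-(tert-butyldimethylsilyloxy)prop-1-enyl]-2,6-dimethoxyphenoxy}-3-methylbut-3-en-2-ol; 10 triethyl orthoacetate
Product: 13 ethyl (E)-6-{4-[(E)-3-(tert-butyldimethylsilyloxy)prop-1-enyl]-2,6-dimethoxyphenoxy}-4-methylhex-4-enoate, via mixed orthoester 11 (not isolated), via ketene acetal 12 (not isolated)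
Conditions: MeC(OEt)3 (excess), EtCO2H (cat.), 135–140 °C, EtOH distilled off
Reagents that add atoms: triethyl orthoacetate (10), CCOC(C)(OCC)OCC
Why: In this Johnson orthoester Claisen rearrangement EtCO2H catalyses exchange of one ethoxy group of 10 for the secondary hydroxyl of 9 to give 11, and loss of a second molecule of EtOH at 135–140 °C gives the ketene acetal 12. Compound 12 is an allyl vinyl ether and undergoes a concerted [3,3] sigmatropic shift through a chair transition state, in which the ketene acetal CH2 bonds to the terminal CH2 of the isopropenyl group (the C4–C5 bond), the alkene moves to C2=C3 and the former carbinol oxygen becomes the ester carbonyl at C6. The closest known reaction type is the orthoacetate Claisen rearrangement of secondary isopropenyl carbinols to (E)-4-methylalk-4-enoates. No ring is closed and no stereocentre is formed; the racemic carbinol centre of 9 becomes the sp2 carbon C2. The selectivity needed is E geometry at C2=C3, and the substrate secures it: in the chair the aryloxymethyl group on the carbinol carbon takes the equatorial position, because the axial position would place it 1,3-diaxial to the ethoxy group on the ketene acetal carbon. Only one hydroxyl can enter the exchange because the cinnamyl alcohol is silylated, and the weak acid with continuous removal of EtOH should leave the silyl ether and both ethers intact. The product is an allyl aryl ether, but both ortho positions carry methoxy groups and the para position carries the propenyl chain, so an aromatic Claisen shift has no free terminus at this temperature.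

Step 7
Reactants: 13 ethyl (E)-6-{4-[(E)-3-(tert-butyldimethylsilyloxy)prop-1-enyl]-2,6-dimethoxyphenoxy}-4-methylhex-4-enoate; 14 N,O-dimethylhydroxylamine hydrochloride
Product: 15 (E)-6-{4-[(E)-3-(tert-butyldimethylsilyloxy)prop-1-enyl]-2,6-dimethoxyphenoxy}-N-methoxy-N,4-dimethylhex-4-enamide
Conditions: MeNH(OMe)·HCl, i-PrMgCl, THF, −20 to 0 °C
Reagents that add atoms: N,O-dimethylhydroxylamine hydrochloride (14), CNOC.Cl
Why: Weinreb amide formation by aminolysis of the ethyl ester with the chloromagnesium amide made in the flask from 14 and i-PrMgCl; deprotonation of the amine outruns addition of i-PrMgCl to the ester at −20 °C, and the silyl ether, aryl ether and alkenes are inert.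

Step 8
Reactants: 15 (E)-6-{4-[(E)-3-(tert-butyldimethylsilyloxy)prop-1-enyl]-2,6-dimethoxyphenoxy}-N-methoxy-N,4-dimethylhex-4-enamide; 5 isopropenylmagnesium bromide
Product: 16 (E)-8-{4-[(E)-3-(tert-butyldimethylsilyloxy)prop-1-enyl]-2,6-dimethoxyphenoxy}-2,6-dimethylocta-1,6-dien-3-one
Conditions: CH2=C(CH3)MgBr (2.5 equiv), THF, 0 °C; inverse quench into cold aq. NH4Cl
Reagents that add atoms: isopropenylmagnesium bromide (5), C=C(C)[Mg]Br
Why: Weinreb ketone synthesis; the chelated tetrahedral magnesium intermediate resists a second addition and releases the enone only on quench, and the cold inverse quench limits conjugate addition of the liberated N,O-dimethylhydroxylamine to the α-methylene ketone.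

Step 9
Reactants: 16 (E)-8-{4-[(E)-3-(tert-butyldimethylsilyloxy)prop-1-enyl]-2,6-dimethoxyphenoxy}-2,6-dimethylocta-1,6-dien-3-one
Product: 17 (3R,6E)-8-{4-[(E)-3-(tert-butyldimethylsilyloxy)prop-1-enyl]-2,6-dimethoxyphenoxy}-2,6-dimethylocta-1,6-dien-3-ol
Conditions: (3aS)-1-methyl-3,3-diphenyltetrahydro-1H,3H-pyrrolo[1,2-c][1,3,2]oxazaborole [(S)-Me-CBS] (0.2 equiv), catecholborane, toluene, −78 °C
Reagents that add atoms: none
Why: Corey–Bakshi–Shibata reduction; the ketone binds the ring boron of the (S)-oxazaborolidine with the isopropenyl group (large) turned away from the catalyst, and hydride is delivered from the nitrogen-bound borane through a six-membered transition state to the Si face (O > C7 > C5). By analogy with aryl methyl ketones, which this catalyst reduces to (R)-carbinols, the (R)-alcohol should result; catecholborane at −78 °C is not expected to hydroborate the alkenes.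

Step 10
Reactants: 17 (3R,6E)-8-{4-[(E)-3-(tert-butyldimethylsilyloxy)prop-1-enyl]-2,6-dimethoxyphenoxy}-2,6-dimethylocta-1,6-dien-3-ol
Product: 18 (3R,6E)-8-{4-[(E)-3-hydroxyprop-1-enyl]-2,6-dimethoxyphenoxy}-2,6-dimethylocta-1,6-dien-3-ol
Conditions: Bu4NF, THF, 0 °C to rt
Reagents that add atoms: none
Why: Fluoride-mediated desilylation of the primary silyl ether; the non-acidic conditions spare the allyl aryl ether, the electron-rich cinnamyl alcohol and the secondary allylic alcohol, and the C6 stereocentre is not touched.

## Compound list

1 | methyl sinapate, methyl (E)-3-(4-hydroxy-3,5-dimethoxyphenyl)prop-2-enoate | COC(=O)/C=C/c1cc(OC)c(O)c(OC)c1 | starting material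
2 | bromoacetaldehyde diethyl acetal (2-bromo-1,1-diethoxyethane) | CCOC(CBr)OCC | starting material
3 | methyl (E)-3-[4-(2,2-diethoxyethoxy)-3,5-dimethoxyphenyl]prop-2-enoate | CCOC(COc1c(OC)cc(/C=C/C(=O)OC)cc1OC)OCC | intermediate
4 | methyl (E)-3-[3,5-dimethoxy-4-(2-oxoethoxy)phenyl]prop-2-enoate | O=CCOc1c(OC)cc(/C=C/C(=O)OC)cc1OC | intermediate
5 | isopropenylmagnesium bromide | C=C(C)[Mg]Br | starting material
6 | methyl (E)-3-[4-(2-hydroxy-3-methylbut-3-enyloxy)-3,5-dimethoxyphenyl]prop-2-enoate (racemic) | C=C(C)C(O)COc1c(OC)cc(/C=C/C(=O)OC)cc1OC | intermediate
7 | rac-1-{4-[(E)-3-hydroxyprop-1-enyl]-2,6-dimethoxyphenoxy}-3-methylbut-3-en-2-ol | C=C(C)C(O)COc1c(OC)cc(/C=C/CO)cc1OC | intermediate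
8 | tert-butyldimethylsilyl chloride | CC(C)(C)[Si](C)(C)Cl | starting material
9 | rac-1-{4-[(E)-3-(tert-butyldimethylsilyloxy)prop-1-enyl]-2,6-dimethoxyphenoxy}-3-methylbut-3-en-2-ol | C=C(C)C(O)COc1c(OC)cc(/C=C/CO[Si](C)(C)C(C)(C)C)cc1OC | intermediate
10 | triethyl orthoacetate | CCOC(C)(OCC)OCC | starting material
11 | mixed orthoester: the 1,1-diethoxyethyl ether of 9 at its secondary hydroxyl (racemic) | C=C(C)C(COc1c(OC)cc(/C=C/CO[Si](C)(C)C(C)(C)C)cc1OC)OC(C)(OCC)OCC | intermediate
12 | ketene acetal: the 1-ethoxyvinyl ether of 9 at its secondary hydroxyl (racemic) | C=C(C)C(COc1c(OC)cc(/C=C/CO[Si](C)(C)C(C)(C)C)cc1OC)OC(=C)OCC | intermediate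
13 | ethyl (E)-6-{4-[(E)-3-(tert-butyldimethylsilyloxy)prop-1-enyl]-2,6-dimethoxyphenoxy}-4-methylhex-4-enoate | CCOC(=O)CC/C(C)=C/COc1c(OC)cc(/C=C/CO[Si](C)(C)C(C)(C)C)cc1OC | intermediate
14 | N,O-dimethylhydroxylamine hydrochloride | CNOC.Cl | starting material
15 | (E)-6-{4-[(E)-3-(tert-butyldimethylsilyloxy)prop-1-enyl]-2,6-dimethoxyphenoxy}-N-methoxy-N,4-dimethylhex-4-enamide | CON(C)C(=O)CC/C(C)=C/COc1c(OC)cc(/C=C/CO[Si](C)(C)C(C)(C)C)cc1OC | intermediate
16 | (E)-8-{4-[(E)-3-(tert-butyldimethylsilyloxy)prop-1-enyl]-2,6-dimethoxyphenoxy}-2,6-dimethylocta-1,6-dien-3-one | C=C(C)C(=O)CC/C(C)=C/COc1c(OC)cc(/C=C/CO[Si](C)(C)C(C)(C)C)cc1OC | intermediate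
17 | (3R,6E)-8-{4-[(E)-3-(tert-butyldimethylsilyloxy)prop-1-enyl]-2,6-dimethoxyphenoxy}-2,6-dimethylocta-1,6-dien-3-ol | C=C(C)[C@H](O)CC/C(C)=C/COc1c(OC)cc(/C=C/CO[Si](C)(C)C(C)(C)C)cc1OC | intermediate
18 | (3R,6E)-8-{4-[(E)-3-hydroxyprop-1-enyl]-2,6-dimethoxyphenoxy}-2,6-dimethylocta-1,6-dien-3-ol | C=C(C)[C@H](O)CC/C(C)=C/COc1c(OC)cc(/C=C/CO)cc1OC | target

## Step count and risk

Total step count: 10. Longest linear sequence: 10 steps, from 1 to 18; the route is linear, and 2, 5, 8, 10 and 14 are purchased reagents.

**Step 6 (key step).** The exchange and elimination that lead to the ketene acetal may be slow, because the carbinol is secondary, hindered by the 2-methylallyl group and deactivated by the β-aryloxy group. Long heating with acid then invites ionisation of the electron-rich cinnamyl silyl ether or of the new allyl aryl ether, and a boat pathway could erode the E selectivity. The fallback is an Ireland–Claisen rearrangement, which needs neither acid nor heat; it sets out from 9 and comes back at 15. Compound 9 would be acetylated (Ac2O, pyridine, 4-(dimethylamino)pyridine) to the acetate F1. LiN(i-Pr)2 in THF at −78 °C followed by Me3SiCl should give the trimethylsilyl ketene acetal F2, which rearranges on warming to room temperature through the same chair to the silyl ester F3. Neutral aqueous work-up liberates the acid F4, which is activated with 1,1′-carbonyldiimidazole and treated with 14 and Et3N to give 15.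

**Step 1.** Displacement at the deactivated β,β-dialkoxyethyl bromide by a phenoxide flanked by two methoxy groups may be slow, and at the temperature required dehydrobromination of 2 or cleavage of the methyl ester may compete. The fallback sets out from 1 and comes back at 4, bypassing 3. Hydroxyethylation of 1 with ethylene carbonate (K2CO3, DMF, 120 °C) should give the hydroxyethyl ether F5, and oxidation with Dess–Martin periodinane in CH2Cl2 gives 4.

**Step 3.** Chemoselectivity may be incomplete: the Grignard reagent could attack the enoate, the sensitive aldehyde could enolise and self-condense, and residual hydrate would consume reagent. The fallback removes the ester before any organometallic step; it sets out from 3 and comes back at 9, in the same number of steps. Reduction of 3 with i-Bu2AlH would give the acetal alcohol F6, and silylation with 8 and imidazole the silyl ether acetal F7. The acetal is then cleaved under non-protic conditions that a silyl ether survives (Et3SiOSO2CF3, 2,4,6-collidine, CH2Cl2, 0 °C, then water) to the aldehyde F8, and addition of 5 at −78 °C gives 9.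

**Step 9.** Facial discrimination between the isopropenyl group and the unbranched chain may be insufficient, and uncatalysed background reduction would lower the enantiomeric purity further.

## Further compounds

F1 | step 6 | rac-1-{4-[(E)-3-(tert-butyldimethylsilyloxy)prop-1-enyl]-2,6-dimethoxyphenoxy}-3-methylbut-3-en-2-yl acetate | C=C(C)C(COc1c(OC)cc(/C=C/CO[Si](C)(C)C(C)(C)C)cc1OC)OC(C)=O
F2 | step 6 | trimethylsilyl ketene acetal of F1, the 1-(trimethylsilyloxy)vinyl ether of 9 (racemic) | C=C(C)C(COc1c(OC)cc(/C=C/CO[Si](C)(C)C(C)(C)C)cc1OC)OC(=C)O[Si](C)(C)C
F3 | step 6 | trimethylsilyl (E)-6-{4-[(E)-3-(tert-butyldimethylsilyloxy)prop-1-enyl]-2,6-dimethoxyphenoxy}-4-methylhex-4-enoate | C[Si](C)(C)OC(=O)CC/C(C)=C/COc1c(OC)cc(/C=C/CO[Si](C)(C)C(C)(C)C)cc1OC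
F4 | step 6 | (E)-6-{4-[(E)-3-(tert-butyldimethylsilyloxy)prop-1-enyl]-2,6-dimethoxyphenoxy}-4-methylhex-4-enoic acid | OC(=O)CC/C(C)=C/COc1c(OC)cc(/C=C/CO[Si](C)(C)C(C)(C)C)cc1OC
F5 | step 1 | methyl (E)-3-[4-(2-hydroxyethoxy)-3,5-dimethoxyphenyl]prop-2-enoate | OCCOc1c(OC)cc(/C=C/C(=O)OC)cc1OC
F6 | step 3 | (E)-3-[4-(2,2-diethoxyethoxy)-3,5-dimethoxyphenyl]prop-2-en-1-ol | CCOC(COc1c(OC)cc(/C=C/CO)cc1OC)OCC
F7 | step 3 | tert-butyl{(E)-3-[4-(2,2-diethoxyethoxy)-3,5-dimethoxyphenyl]prop-2-enyloxy}dimethylsilane | CCOC(COc1c(OC)cc(/C=C/CO[Si](C)(C)C(C)(C)C)cc1OC)OCC
F8 | step 3 | 2-{4-[(E)-3-(tert-butyldimethylsilyloxy)prop-1-enyl]-2,6-dimethoxyphenoxy}acetaldehyde | O=CCOc1c(OC)cc(/C=C/CO[Si](C)(C)C(C)(C)C)cc1OC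
A1 | alternative 1 | methyl (E)-3-{4-[(2E,6E)-8-hydroxy-3,7-dimethylocta-2,6-dienyloxy]-3,5-dimethoxyphenyl}prop-2-enoate | OC/C(C)=C/CC/C(C)=C/COc1c(OC)cc(/C=C/C(=O)OC)cc1OC
A2 | alternative 1 | methyl (E)-3-{4-[(2E,6R,7R)-6,7-epoxy-8-hydroxy-3,7-dimethyloct-2-enyloxy]-3,5-dimethoxyphenyl}prop-2-enoate | OC[C@@]1(C)O[C@@H]1CC/C(C)=C/COc1c(OC)cc(/C=C/C(=O)OC)cc1OC
A3 | alternative 2 | (3R)-3-(tert-butyldimethylsilyloxy)-2-methylhept-1-en-6-yne | C=C(C)[C@H](O[Si](C)(C)C(C)(C)C)CCC#C
A4 | alternative 2 | formaldehyde | C=O
A5 | alternative 2 | (2E,6R)-6-(tert-butyldimethylsilyloxy)-3,7-dimethylocta-2,7-dien-1-ol | C=C(C)[C@H](O[Si](C)(C)C(C)(C)C)CC/C(C)=C/CO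
A6 | alternative 3 | methyl (E)-3-{4-[(2E)-3,7-dimethylocta-2,6-dienyloxy]-3,5-dimethoxyphenyl}prop-2-enoate | CC(C)=CCC/C(C)=C/COc1c(OC)cc(/C=C/C(=O)OC)cc1OC
A7 | alternative 3 | methyl (E)-3-{3,5-dimethoxy-4-[(2E)-3-methyl-6-oxohex-2-enyloxy]phenyl}prop-2-enoate | O=CCC/C(C)=C/COc1c(OC)cc(/C=C/C(=O)OC)cc1OC
A8 | alternative 3 | 2-bromopropene | C=C(C)Br
A9 | alternative 3 | methyl (E)-3-{4-[(2E,6R)-6-hydroxy-3,7-dimethylocta-2,7-dienyloxy]-3,5-dimethoxyphenyl}prop-2-enoate | C=C(C)[C@H](O)CC/C(C)=C/COc1c(OC)cc(/C=C/C(=O)OC)cc1OC
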